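## Retrosynthetic overview
- The target is an isomer of a ten-membered "dehydroglaucolide" carrying a cis-4,5-epoxide, a Δ7(11)-12,6-butenolide and a C1 ynone. Loss of H-6 opens the epoxide, and the freed 4-OH bridges to C1, so the furanone is formed last.
- The carbocycle and the lactone come from one operation on an acyclic epoxy-aldehyde/β-bromoenoate. This closes C6–C7, the bond formed when farnesyl diphosphate cyclises, and the C6 alkoxide then lactonises onto C12.
- The acyclic chain comes from opening a C1/O-8 γ-lactone with the acetylide of a C2–C6 epoxy-enynol. Sharpless epoxidation of the enynol sets C4.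
- The east lactone comes from Evans allylation (C10), BINOL–Zn/Ti propiolate addition (C8), anti iodobromination and Stille hydroxymethylation, which together define the tetrasubstituted alkene.
- Ring order: ten-membered carbocycle, then butenolide in the same flask, then 3(2H)-furanone.

Assumption: germacrane numbering (C1–C15) is used throughout, and C6 in 21/22 is left undefined because step 11 erases it.

## Route

Step 1
Reactants: 1 (R)-4-benzyl-3-propanoyl-1,3-oxazolidin-2-one; 2 allyl iodide
Product: 4 (R)-4-benzyl-3-[(2S)-2-methylpent-4-enoyl]-1,3-oxazolidin-2-one, via sodium Z-enolate 3 (not isolated)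
Conditions: NaN(SiMe3)2, THF, −78 °C; then 2, −78 to −40 °C
Reagents that add atoms: allyl iodide 2, C=CCI
Why: In this Evans asymmetric alkylation the chelated Z-enolate is allylated on the face away from the benzyl group, which sets C10 as S.

Step 2
Reactants: 4 (R)-4-benzyl-3-[(2S)-2-methylpent-4-enoyl]-1,3-oxazolidin-2-one
Product: 6 (R)-4-benzyl-3-[(2S)-2-methyl-4-oxobutanoyl]-1,3-oxazolidin-2-one, via secondary ozonide 5 (not isolated)
Conditions: O3, CH2Cl2, −78 °C; then Me2S, −78 °C to rt
Reagents that add atoms: ozone, [O-][O+]=O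
Why: Criegee ozonolysis with reductive work-up cleaves the only alkene to the C8 aldehyde and leaves C10 untouched.

Step 3
Reactants: 6 (R)-4-benzyl-3-[(2S)-2-methyl-4-oxobutanoyl]-1,3-oxazolidin-2-one; 7 methyl propiolate
Product: 9 methyl 3-[(2S,4S)-4-methyl-5-oxooxolan-2-yl]prop-2-ynoate, via hydroxy imide 8 (not isolated)
Conditions: 7, Et2Zn, (R)-BINOL (40 mol %), HMPA, CH2Cl2, rt; Ti(OiPr)4; then 6, rt; aq NH4Cl
Reagents that add atoms: methyl propiolate 7, C#CC(=O)OC
Why: In this BINOL–titanium/zinc asymmetric alkynylation the (R)-ligand is expected to deliver the alkynylzinc to the Re face (inferred from the facial sense of BINOL–titanium dialkylzinc additions, so to be confirmed) and so set C8 as S, after which the zinc alkoxide attacks the imide carbonyl (5-exo-trig lactonisation), expelling the auxiliary and masking O-8 and C1 in one ring.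

Step 4
Reactants: 9 methyl 3-[(2S,4S)-4-methyl-5-oxooxolan-2-yl]prop-2-ynoate
Product: 10 methyl (2E)-3-bromo-2-iodo-3-[(2S,4S)-4-methyl-5-oxooxolan-2-yl]prop-2-enoate
Conditions: IBr, CH2Cl2, 0 °C to rt, dark
Reagents that add atoms: iodine monobromide, BrI
Why: Anti iodohalogenation of the alkynoate puts iodine on the α-carbon C11 and bromide on the β-carbon C7, so Br is cis to CO2Me and C8 is cis to the future C13, and no other π bond is present to compete.

Step 5
Reactants: 10 methyl (2E)-3-bromo-2-iodo-3-[(2S,4S)-4-methyl-5-oxooxolan-2-yl]prop-2-enoate; 11 (tributylstannyl)methanol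
Product: 13 methyl (2Z)-2-(acetoxymethyl)-3-bromo-3-[(2S,4S)-4-methyl-5-oxooxolan-2-yl]prop-2-enoate, via allylic alcohol 12 (not isolated)
Conditions: Pd2(dba)3 (5 mol %), AsPh3, CuI (10 mol %), NMP, 40 °C; then Ac2O, pyridine, rt
Reagents that add atoms: (tributylstannyl)methanol 11, CCCC[Sn](CCCC)(CCCC)CO; acetic anhydride, CC(=O)OC(C)=O
Why: Stille hydroxymethylation takes place site-selectively at C–I over C–Br with retention of alkene geometry, as in sequential couplings of α-iodo-β-halo enoates, and the alcohol is acetylated in the same flask.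

Step 6
Reactants: 14 (Z)-3-methylpent-2-en-4-yn-1-ol
Product: 15 [(2S,3R)-3-ethynyl-3-methyloxiran-2-yl]methanol
Conditions: Ti(OiPr)4 (10 mol %), L-(+)-diethyl tartrate (12 mol %), t-BuOOH, 4 Å MS, CH2Cl2, −20 °C
Reagents that add atoms: tert-butyl hydroperoxide, CC(C)(C)OO
Why: Katsuki–Sharpless epoxidation with the L-(+)-tartrate attacks the same face as in nerol and gives the (2S,3R) cis-epoxide, whose quaternary carbon is the future (4S) centre because its C–O bond is never broken.

Step 7
Reactants: 15 [(2S,3R)-3-ethynyl-3-methyloxiran-2-yl]methanol; 13 methyl (2Z)-2-(acetoxymethyl)-3-bromo-3-[(2S,4S)-4-methyl-5-oxooxolan-2-yl]prop-2-enoate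
Product: 17 methyl (2Z,4S,6S)-2-(acetoxymethyl)-3-bromo-4-hydroxy-9-[(2R,3S)-3-(hydroxymethyl)-2-methyloxiran-2-yl]-6-methyl-7-oxonon-2-en-8-ynoate, via dilithio acetylide alkoxide 16 (not isolated)
Conditions: n-BuLi (2 equiv per 15), THF, −78 °C; then 13, −78 °C; AcOH, −78 °C
Reagents that add atoms: none
Why: The lithium acetylide is acylated by the γ-lactone, which is more electrophilic than the acyclic esters at −78 °C, and the tetrahedral adduct survives until the cold quench, so a single addition gives the C1 ynone and frees O-8 without acetyl migration.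

Step 8
Reactants: 17 methyl (2Z,4S,6S)-2-(acetoxymethyl)-3-bromo-4-hydroxy-9-[(2R,3S)-3-(hydroxymethyl)-2-methyloxiran-2-yl]-6-methyl-7-oxonon-2-en-8-ynoate
Product: 18 methyl (2Z,4S,6S)-2-(acetoxymethyl)-3-bromo-9-[(2R,3R)-3-formyl-2-methyloxiran-2-yl]-4-hydroxy-6-methyl-7-oxonon-2-en-8-ynoate
Conditions: TEMPO (10 mol %), PhI(OAc)2, CH2Cl2, 0 °C to rt
Reagents that add atoms: none
Why: Oxoammonium (TEMPO/PhI(OAc)2) oxidation takes the primary C6 alcohol to the aldehyde much faster than it touches the hindered secondary C8 carbinol.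

Step 9
Reactants: 18 methyl (2Z,4S,6S)-2-(acetoxymethyl)-3-bromo-9-[(2R,3R)-3-formyl-2-methyloxiran-2-yl]-4-hydroxy-6-methyl-7-oxonon-2-en-8-ynoate; 19 3-methylbut-2-enoyl chloride
Product: 20 methyl (2Z,4S,6S)-2-(acetoxymethyl)-3-bromo-9-[(2R,3R)-3-formyl-2-methyloxiran-2-yl]-6-methyl-4-[(3-methylbut-2-enoyl)oxy]-7-oxonon-2-en-8-ynoate
Conditions: 19, pyridine, CH2Cl2, 0 °C
Reagents that add atoms: 3-methylbut-2-enoyl chloride 19, CC(C)=CC(=O)Cl
Why: O-Acylation of the only free hydroxyl installs the senecioate with retention at C8, and the weak base limits deconjugation of the acyl group.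

Step 10
Reactants: 20 methyl (2Z,4S,6S)-2-(acetoxymethyl)-3-bromo-9-[(2R,3R)-3-formyl-2-methyloxiran-2-yl]-6-methyl-4-[(3-methylbut-2-enoyl)oxy]-7-oxonon-2-en-8-ynoate
Product: 22 (4R,5S,8S,10S)-13-acetoxy-4,5-epoxy-8-(3-methylbut-2-enoyloxy)-1-oxogermacr-7(11)-en-2-yn-12,6-olide, via seco hydroxy ester 21 (not isolated)
Conditions: CrCl2 (15 equiv), NiCl2 (10 mol %), DMSO–THF, 2 mM, syringe pump, rt
Reagents that add atoms: none
Why: In this Nozaki–Hiyama–Kishi macrocyclisation zerovalent nickel inserts into the activated C7–Br bond, the alkenyl group passes with retention to trivalent chromium and adds only to the aldehyde to close C6–C7, the alkoxide cis to CO2Me lactonises at once, the cis-epoxide supplies the turn next to the alkyne, and the C6 configuration does not matter because it is erased in step 11.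

Step 11
Reactants: 22 (4R,5S,8S,10S)-13-acetoxy-4,5-epoxy-8-(3-methylbut-2-enoyloxy)-1-oxogermacr-7(11)-en-2-yn-12,6-olide
Product: 26 (4S,5E,8S,10S)-13-acetoxy-1,4-epoxy-8-(3-methylbut-2-enoyloxy)-3-oxogermacra-1,5,7(11)-trien-12,6-olide, via enaminone 23 (not isolated), via tertiary carbinol 24 (not isolated), via furaniminium acetate 25 (not isolated)
Conditions: Et2NH (1.5 equiv), THF–EtOH, 0 °C to rt; then AcOH–H2O, rt
Reagents that add atoms: water, O
Why: Proposed new method: this is a glaucolide-to-hirsutinolide type isomerisation run on a strained cyclodecynone, in which Et2NH adds to C3 of the ynone (a strain-releasing aza-Michael addition that gives the enaminone form of the C1/C3 diketone), the amine removes the vinylogously acidic H-6 and the furanolate expels the C5–O bond of the epoxide (vinylogous E1cB) so that the Δ5 enol lactone forms with C4 and C7 cis (the geometry the bridged ring should favour) while the C4–O bond and hence the (4S) centre stay intact, and the freed 4-OH closes transannularly on C1 with loss of water to an iminium ion that aqueous acid hydrolyses to the C3 ketone; the closest known reactions are the diethylamine conversion of 4-hydroxyalk-2-ynones into 3(2H)-furanones and the mild base- or silica-induced change of glaucolides into hirsutinolides.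

## Compound list
1 | (R)-4-benzyl-3-propanoyl-1,3-oxazolidin-2-one | CCC(=O)N1[C@H](Cc2ccccc2)COC1=O | starting material
2 | allyl iodide | C=CCI | starting material
3 | sodium Z-enolate of 1 | C/C=C(\[O-])N1[C@H](Cc2ccccc2)COC1=O.[Na+] | intermediate
4 | (R)-4-benzyl-3-[(2S)-2-methylpent-4-enoyl]-1,3-oxazolidin-2-one | C=CC[C@H](C)C(=O)N1[C@H](Cc2ccccc2)COC1=O | intermediate
5 | secondary ozonide (1,2,4-trioxolane) of 4 | C1OC(C[C@H](C)C(=O)N2[C@H](Cc3ccccc3)COC2=O)OO1 | intermediate
6 | (R)-4-benzyl-3-[(2S)-2-methyl-4-oxobutanoyl]-1,3-oxazolidin-2-one | O=CC[C@H](C)C(=O)N1[C@H](Cc2ccccc2)COC1=O | intermediate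
7 | methyl propiolate | C#CC(=O)OC | starting material
8 | (4S,6S)-hydroxy imide (present as its zinc alkoxide) | COC(=O)C#C[C@@H](O)C[C@H](C)C(=O)N1[C@H](Cc2ccccc2)COC1=O | intermediate
9 | methyl 3-[(2S,4S)-4-methyl-5-oxooxolan-2-yl]prop-2-ynoate | COC(=O)C#C[C@@H]1C[C@H](C)C(=O)O1 | intermediate
10 | methyl (2E)-3-bromo-2-iodo-3-[(2S,4S)-4-methyl-5-oxooxolan-2-yl]prop-2-enoate | COC(=O)/C(I)=C(\Br)[C@@H]1C[C@H](C)C(=O)O1 | intermediate
11 | (tributylstannyl)methanol | CCCC[Sn](CCCC)(CCCC)CO | starting material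
12 | methyl (2Z)-3-bromo-2-(hydroxymethyl)-3-[(2S,4S)-4-methyl-5-oxooxolan-2-yl]prop-2-enoate | COC(=O)/C(CO)=C(\Br)[C@@H]1C[C@H](C)C(=O)O1 | intermediate
13 | methyl (2Z)-2-(acetoxymethyl)-3-bromo-3-[(2S,4S)-4-methyl-5-oxooxolan-2-yl]prop-2-enoate | COC(=O)/C(COC(C)=O)=C(\Br)[C@@H]1C[C@H](C)C(=O)O1 | intermediate
14 | (Z)-3-methylpent-2-en-4-yn-1-ol | OC/C=C(C)\C#C | starting material
15 | [(2S,3R)-3-ethynyl-3-methyloxiran-2-yl]methanol | OC[C@@H]1O[C@]1(C)C#C | intermediate
16 | dilithio acetylide alkoxide of 15 | [Li+].[Li+].[O-]C[C@@H]1O[C@]1(C)C#[C-] | intermediate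
17 | C6,C8-diol ynone (open chain, 2Z,4S,6S; epoxide 2R,3S) | OC[C@@H]1O[C@]1(C)C#CC(=O)[C@@H](C)C[C@H](O)/C(Br)=C(\COC(C)=O)C(=O)OC | intermediate
18 | C6 epoxy aldehyde with free 8-OH | O=C[C@@H]1O[C@]1(C)C#CC(=O)[C@@H](C)C[C@H](O)/C(Br)=C(\COC(C)=O)C(=O)OC | intermediate
19 | 3-methylbut-2-enoyl chloride | CC(C)=CC(=O)Cl | starting material
20 | cyclisation precursor: epoxy aldehyde, ynone, 8-senecioate, (Z)-β-bromoenoate | O=C[C@@H]1O[C@]1(C)C#CC(=O)[C@@H](C)C[C@H](OC(=O)C=C(C)C)/C(Br)=C(\COC(C)=O)C(=O)OC | intermediate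
21 | ten-membered C6 carbinol with the C12 methyl ester still open (present as its chromium alkoxide) | CC(=O)OC/C(C(=O)OC)=C1/C(O)[C@@H]2O[C@]2(C)C#CC(=O)[C@@H](C)C[C@@H]1OC(=O)C=C(C)C | intermediate
22 | (4R,5S,8S,10S)-13-acetoxy-4,5-epoxy-8-(3-methylbut-2-enoyloxy)-1-oxogermacr-7(11)-en-2-yn-12,6-olide | CC(=O)OCC1=C2C(OC1=O)[C@@H]3O[C@]3(C)C#CC(=O)[C@@H](C)C[C@@H]2OC(=O)C=C(C)C | intermediate
23 | 3-(diethylamino)-2-en-1-one adduct of 22, epoxide intact | CC(=O)OCC1=C2C(OC1=O)[C@@H]3O[C@]3(C)C(=CC(=O)[C@@H](C)C[C@@H]2OC(=O)C=C(C)C)N(CC)CC | intermediate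
24 | (4S)-4-hydroxy Δ5 enol lactone enaminone | CC(=O)OCC1=C2/C(=C\[C@](C)(O)C(=CC(=O)[C@@H](C)C[C@@H]2OC(=O)C=C(C)C)N(CC)CC)OC1=O | intermediate
25 | 1,4-epoxy-bridged 3-(diethyliminio)furan acetate | CC(=O)OCC1=C2/C(=C\[C@]3(C)OC(=CC3=[N+](CC)CC)[C@@H](C)C[C@@H]2OC(=O)C=C(C)C)OC1=O.CC(=O)[O-] | intermediate
26 | CNP0102620.1, (4S,5E,8S,10S)-13-acetoxy-1,4-epoxy-8-(3-methylbut-2-enoyloxy)-3-oxogermacra-1,5,7(11)-trien-12,6-olide | CC(=O)OCC1=C2/C(=C\[C@]3(C)OC(=CC3=O)[C@@H](C)C[C@@H]2OC(=O)C=C(C)C)OC1=O | target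

## Step count and risks
Total step count: 11. Longest linear sequence: 10 (steps 1–5 and 7–11).

**Step 10.**
- Risk: the closure forms a strained ten-membered ring. Divalent chromium may also reduce the ynone or the epoxy aldehyde, and a bromide is less reactive than an iodide.
- Fallback, setting out from 20: use the C13 allylic acetate rather than the C7–Br bond as the pronucleophile. Pd(PPh3)4 with indium monoiodide (InI) turns it into an allylindium, which adds through C7 (SE2′, the π-nucleophile mode of the cyclase) to the C6 aldehyde.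
- Lactonisation then gives the 7-bromo-11(13)-methylene-12,6-olide F1.
- AgOAc returns acetate to C13 by SN2′ displacement of the tertiary allylic bromide. This comes back to the route at 22.

**Step 11.**
- Risk: the amine may displace the 13-acetate, epimerise C10, or stop at the enaminone.
- Fallback, setting out from 22: split the cascade and drop the amine. Catalytic DBU (or Et3N on silica) performs only the vinylogous epoxide opening and gives the (4S)-4-hydroxy-2-yn-1-one Δ5 enol lactone F2.
- Ph3PAuNTf2 in wet toluene then cycloisomerises the 4-hydroxy ynone to the 3(2H)-furanone by π-acid catalysis. This comes back to the route at 26.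

**Step 5.**
- Risk: zerovalent palladium may cause loss of the vicinal halogens or may couple at C–Br.
- Fallback, setting out from 10: bring in C13 as carbon monoxide. Pd(PPh3)4, CO (1 atm) and slow addition of Bu3SnH give the 2-formyl-3-bromoenoate F3.
- NaBH4/CeCl3 reduces F3 to the allylic alcohol. This comes back to the route at 12, which is acetylated as before.

Further compounds
F1 | step 10 | 7-bromo-11(13)-methylene-12,6-olide (4,5-epoxide, 2-yn-1-one and 8-senecioate retained; C6 and C7 undefined) | C=C1C(=O)OC2[C@@H]3O[C@]3(C)C#CC(=O)[C@@H](C)C[C@H](OC(=O)C=C(C)C)C12Br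
F2 | step 11 | (4S,5E,8S,10S)-13-acetoxy-4-hydroxy-8-(3-methylbut-2-enoyloxy)-1-oxogermacra-5,7(11)-dien-2-yn-12,6-olide | CC(=O)OCC1=C2/C(=C\[C@](C)(O)C#CC(=O)[C@@H](C)C[C@@H]2OC(=O)C=C(C)C)OC1=O
F3 | step 5 | methyl (2Z)-3-bromo-2-formyl-3-[(2S,4S)-4-methyl-5-oxooxolan-2-yl]prop-2-enoate | COC(=O)/C(C=O)=C(\Br)[C@@H]1C[C@H](C)C(=O)O1
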